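The route rests on cutting the C13–C14 bond inside the contiguous C13/C14/C15 triol of the acyl chain (numbered from the ester carbonyl C1). Reading C15 as a ketone makes this an aldol bond. The key step adds the dicyclohexylboron enolate of a C14–C23 ketone, whose O14 and O17 are tied into a temporary seven-membered di-tert-butylsilylene ring, to the complete C1–C13 chloropentaenoate aldehyde that already carries the cyclohexane ester. The ring locks the E enolate, so one operation joins both halves and sets the 13,14-anti diol under Felkin control from C12. Hydroxyl-directed reduction then sets C15, and the silylene leaves in the final desilylation.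

Key step: step 21

Remark: locants C1–C23 (acyl chain) and C1'–C6' (ring) of the target are used for all intermediates, and compounds 1, 5, 8, 9, 12, 14, 24, 25 and 30 are assumed to be commercially available.

Step 1
Reactants: 1 (1S)-cyclohex-3-ene-1-carboxylic acid
Product: 2 (1S,3R,4S)-3,4-dihydroxycyclohexane-1-carboxylic acid
Conditions: OsO4 (1 mol %), NMO, acetone/H2O, rt
Reagents that add atoms: N-methylmorpholine N-oxide C[N+]1([O-])CCOCC1; water O
Why: Catalytic osmium tetroxide syn-dihydroxylation should add to the ring alkene mainly on the face anti to the C1' carboxyl group, which sets C3' (R) and C4' (S) together; the minor all-cis diol is expected and is removed by chromatography after step 2.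

Step 2
Reactants: 2 (1S,3R,4S)-3,4-dihydroxycyclohexane-1-carboxylic acid
Product: 3 prop-2-en-1-yl (1S,3R,4S)-3,4-dihydroxycyclohexane-1-carboxylate
Conditions: allyl bromide, KHCO3, DMF, rt
Reagents that add atoms: allyl bromide C=CCBr
Why: SN2 O-alkylation of the carboxylate under bicarbonate leaves both hydroxyls untouched and gives an ester that is later removed by zerovalent palladium without acid or base.

Step 3
Reactants: 3 prop-2-en-1-yl (1S,3R,4S)-3,4-dihydroxycyclohexane-1-carboxylate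
Product: 4 prop-2-en-1-yl (1S,3R,4S)-4-[(tert-butyldimethylsilyl)oxy]-3-hydroxycyclohexane-1-carboxylate
Conditions: TBSCl (1.05 equiv), imidazole, DMF, −20 °C
Reagents that add atoms: tert-butyldimethylsilyl chloride CC(C)(C)[Si](C)(C)Cl
Why: Kinetic silylation should select the C4' hydroxyl, because with the ester equatorial this hydroxyl is equatorial while the C3' hydroxyl is axial and slower.

Step 4
Reactants: 5 ethyl (2E)-4-(diethoxyphosphoryl)but-2-enoate
Product: 6 (2E)-4-(diethoxyphosphoryl)but-2-enoic acid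
Conditions: LiOH (1.0 equiv), THF/H2O, 0 °C; then 1 M HCl
Reagents that add atoms: lithium hydroxide [Li+].[OH-]
Why: Saponification with one equivalent of hydroxide cleaves the carboxylic ester much faster than the phosphonate esters.

Step 5
Reactants: 4 prop-2-en-1-yl (1S,3R,4S)-4-[(tert-butyldimethylsilyl)oxy]-3-hydroxycyclohexane-1-carboxylate; 6 (2E)-4-(diethoxyphosphoryl)but-2-enoic acid
Product: 7 prop-2-en-1-yl (1S,3R,4S)-4-[(tert-butyldimethylsilyl)oxy]-3-{[(2E)-4-(diethoxyphosphoryl)but-2-enoyl]oxy}cyclohexane-1-carboxylate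
Conditions: DCC, DMAP (cat.), CH2Cl2, 0 °C → rt
Reagents that add atoms: none
Why: Steglich esterification acylates the only free hydroxyl (axial C3'–OH) and so fixes the ester on the correct ring oxygen.

Step 6
Reactants: 8 (2E)-3-iodoprop-2-en-1-ol; 9 2-(triphenylphosphoranylidene)propanal
Product: 11 (2E,4E)-5-iodo-2-methylpenta-2,4-dienal, via (2E)-3-iodoprop-2-enal 10 (not isolated)
Conditions: MnO2, CH2Cl2, rt; filter; then 9, toluene, 60 °C, dark
Reagents that add atoms: none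
Why: Allylic oxidation with MnO2 followed by Wittig olefination with a stabilised ylide should give the trisubstituted C6=C7 alkene with E geometry while the E alkenyl iodide is retained.

Step 7
Reactants: 12 methyl (2R)-3-hydroxy-2-methylpropanoate
Product: 13 methyl (2R)-3-[(tert-butyldiphenylsilyl)oxy]-2-methylpropanoate
Conditions: TBDPSCl, imidazole, DMF, rt
Reagents that add atoms: tert-butyldiphenylsilyl chloride CC(C)(C)[Si](Cl)(c1ccccc1)c1ccccc1
Why: Silylation of the primary alcohol with the silyl group most resistant to boron Lewis acids prepares the C12 stereocentre (from the chiral pool) for step 9.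

Step 8
Reactants: 13 methyl (2R)-3-[(tert-butyldiphenylsilyl)oxy]-2-methylpropanoate; 14 dimethyl (1-diazo-2-oxopropyl)phosphonate
Product: 16 tert-butyl{[(2S)-2-methylbut-3-yn-1-yl]oxy}diphenylsilane, via silyloxy aldehyde 15 (not isolated)
Conditions: i-Bu2AlH, CH2Cl2, −78 °C; then MeOH, 14, K2CO3, 0 °C → rt
Reagents that add atoms: none
Why: Low-temperature ester-to-aldehyde reduction followed in the same flask by Seyferth–Gilbert homologation with the Ohira–Bestmann reagent gives the terminal alkyne, the mild carbonate conditions at 0 °C preserving the α-stereocentre.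

Step 9
Reactants: 16 tert-butyl{[(2S)-2-methylbut-3-yn-1-yl]oxy}diphenylsilane
Product: 18 tert-butyl{[(2R,3Z)-3-chloro-2-methyl-4-(4,4,5,5-tetramethyl-1,3,2-dioxaborolan-2-yl)but-3-en-1-yl]oxy}diphenylsilane, via alkenyldichloroborane 17 (not isolated)
Conditions: BCl3 (1.1 equiv), CH2Cl2, −78 → 0 °C; then pinacol, Et3N, 0 °C
Reagents that add atoms: boron trichloride ClB(Cl)Cl; pinacol CC(C)(O)C(C)(C)O
Why: Syn chloroboration of a terminal alkyne places chlorine on the internal carbon and boron cis to it on the terminus, which after esterification gives the alkenylboronate that encodes the 10Z chloroalkene.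

Step 10
Reactants: 18 tert-butyl{[(2R,3Z)-3-chloro-2-methyl-4-(4,4,5,5-tetramethyl-1,3,2-dioxaborolan-2-yl)but-3-en-1-yl]oxy}diphenylsilane; 11 (2E,4E)-5-iodo-2-methylpenta-2,4-dienal
Product: 19 (2E,4E,6Z,8R)-9-[(tert-butyldiphenylsilyl)oxy]-7-chloro-2,8-dimethylnona-2,4,6-trienal
Conditions: Pd(PPh3)4 (5 mol %), K3PO4 (aq), THF, 45 °C, dark
Reagents that add atoms: none
Why: Suzuki–Miyaura coupling joins C9 and C10 with retention of both alkene geometries, the alkenyl chloride being inert to Pd(PPh3)4 next to the alkenyl iodide.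

Step 11
Reactants: 19 (2E,4E,6Z,8R)-9-[(tert-butyldiphenylsilyl)oxy]-7-chloro-2,8-dimethylnona-2,4,6-trienal
Product: 20 (2E,4E,6Z,8R)-7-chloro-9-hydroxy-2,8-dimethylnona-2,4,6-trienal
Conditions: Bu4NF, AcOH (1:1), THF, 0 °C → rt
Reagents that add atoms: none
Why: Acetic-acid-buffered fluoride desilylation frees the C13 hydroxyl before the ring silyl ether is present, so no silyl differentiation is needed later.

Step 12
Reactants: 7 prop-2-en-1-yl (1S,3R,4S)-4-[(tert-butyldimethylsilyl)oxy]-3-{[(2E)-4-(diethoxyphosphoryl)but-2-enoyl]oxy}cyclohexane-1-carboxylate; 20 (2E,4E,6Z,8R)-7-chloro-9-hydroxy-2,8-dimethylnona-2,4,6-trienal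
Product: 22 prop-2-en-1-yl (1S,3R,4S)-4-[(tert-butyldimethylsilyl)oxy]-3-{[(2E,4E,6E,8E,10Z,12R)-11-chloro-13-hydroxy-6,12-dimethyltrideca-2,4,6,8,10-pentaenoyl]oxy}cyclohexane-1-carboxylate, via lithiated phosphonate 21 (not isolated)
Conditions: LiN(SiMe3)2 (1.0 equiv), THF, −78 °C; then 20, −78 → 0 °C, dark
Reagents that add atoms: none
Why: Horner–Wadsworth–Emmons olefination of the vinylogous phosphonate anion should give the E C4=C5 alkene, and the free primary alcohol is far less acidic than the phosphonate and is tolerated.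

Step 13
Reactants: 22 prop-2-en-1-yl (1S,3R,4S)-4-[(tert-butyldimethylsilyl)oxy]-3-{[(2E,4E,6E,8E,10Z,12R)-11-chloro-13-hydroxy-6,12-dimethyltrideca-2,4,6,8,10-pentaenoyl]oxy}cyclohexane-1-carboxylate
Product: 23 prop-2-en-1-yl (1S,3R,4S)-4-[(tert-butyldimethylsilyl)oxy]-3-{[(2E,4E,6E,8E,10Z,12R)-11-chloro-6,12-dimethyl-13-oxotrideca-2,4,6,8,10-pentaenoyl]oxy}cyclohexane-1-carboxylate
Conditions: Dess–Martin periodinane, NaHCO3, CH2Cl2, 0 °C; used at once
Reagents that add atoms: none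
Why: Buffered Dess–Martin oxidation gives the β,γ-unsaturated α-methyl aldehyde under neutral conditions that should neither epimerise C12 nor move the C10=C11 bond.

Step 14
Reactants: 24 (2E)-pent-2-enal; 25 tributyl(prop-2-en-1-yl)stannane
Product: 26 (4R,5E)-octa-1,5-dien-4-ol
Conditions: (R)-BINOL (10 mol %), Ti(OiPr)4 (10 mol %), 4 Å MS, CH2Cl2, −20 °C
Reagents that add atoms: none
Why: Keck asymmetric allylation, in which the (R)-BINOL–titanium Lewis acid directs the allylstannane to the Re face of the enal carbonyl (1,2-addition), sets the future C19 as (4R).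

Step 15
Reactants: 26 (4R,5E)-octa-1,5-dien-4-ol
Product: 27 tert-butyl(dimethyl){[(4R,5E)-octa-1,5-dien-4-yl]oxy}silane
Conditions: TBSCl, imidazole, DMF, rt
Reagents that add atoms: tert-butyldimethylsilyl chloride CC(C)(C)[Si](C)(C)Cl
Why: Standard silylation protects the allylic C19 hydroxyl for the rest of the route.

Step 16
Reactants: 27 tert-butyl(dimethyl){[(4R,5E)-octa-1,5-dien-4-yl]oxy}silane
Product: 28 (3R,4E)-3-[(tert-butyldimethylsilyl)oxy]hept-4-enal
Conditions: OsO4 (2 mol %), NaIO4, 2,6-lutidine, dioxane/H2O, 0 °C → rt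
Reagents that add atoms: sodium periodate [Na+].[O-]I(=O)(=O)=O; water O
Why: Johnson–Lemieux cleavage should take the unhindered terminal alkene ahead of the internal alkene, which is shielded and deactivated by the adjacent silyloxy-bearing carbon.

Step 17
Reactants: 28 (3R,4E)-3-[(tert-butyldimethylsilyl)oxy]hept-4-enal
Product: 29 (2S,3S,4E)-3-[(tert-butyldimethylsilyl)oxy]-2-chlorohept-4-enal
Conditions: (5S)-5-benzyl-2,2,3-trimethylimidazolidin-4-one·TFA (10 mol %), 2,3,4,5,6,6-hexachlorocyclohexa-2,4-dien-1-one, acetone, −30 °C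
Reagents that add atoms: 2,3,4,5,6,6-hexachlorocyclohexa-2,4-dien-1-one O=C1C(Cl)=C(Cl)C(Cl)=C(Cl)C1(Cl)Cl
Why: Enamine-catalysed α-chlorination, in which the benzyl group of the (5S)-imidazolidinone blocks one enamine face, should deliver chlorine to give the (2S) chloride (C18) anti to the C19 silyloxy group under catalyst control, the acidic low-temperature medium disfavouring β-elimination.

Step 18
Reactants: 30 1-[(tert-butyldimethylsilyl)oxy]propan-2-one; 29 (2S,3S,4E)-3-[(tert-butyldimethylsilyl)oxy]-2-chlorohept-4-enal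
Product: 32 (4R,5R,6S,7E)-1,6-bis[(tert-butyldimethylsilyl)oxy]-5-chloro-4-hydroxydec-7-en-2-one, via lithium enolate 31 (not isolated)
Conditions: LiN(i-Pr)2, THF, −78 °C; then 29, −78 °C; aq NH4Cl
Reagents that add atoms: none
Why: Lithium aldol addition of the kinetic methyl-side enolate to the α-chloroaldehyde should follow the polar (Cornforth-type) model and give the 17,18-anti chlorohydrin, which sets C17 as (4R).

Step 19
Reactants: 32 (4R,5R,6S,7E)-1,6-bis[(tert-butyldimethylsilyl)oxy]-5-chloro-4-hydroxydec-7-en-2-one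
Product: 33 (4R,5R,6S,7E)-6-[(tert-butyldimethylsilyl)oxy]-5-chloro-1,4-dihydroxydec-7-en-2-one
Conditions: CSA (10 mol %), MeOH/CH2Cl2, 0 °C
Reagents that add atoms: none
Why: Acid-catalysed methanolysis removes the primary silyl ether next to the ketone much faster than the hindered secondary allylic one.

Step 20
Reactants: 33 (4R,5R,6S,7E)-6-[(tert-butyldimethylsilyl)oxy]-5-chloro-1,4-dihydroxydec-7-en-2-one
Product: 34 (7R)-2,2-di-tert-butyl-7-{(1R,2S,3E)-2-[(tert-butyldimethylsilyl)oxy]-1-chlorohex-3-en-1-yl}-1,3,2-dioxasilepan-5-one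
Conditions: t-Bu2Si(OTf)2, 2,6-lutidine, CH2Cl2 (0.01 M), 0 °C
Reagents that add atoms: di-tert-butylsilyl bis(trifluoromethanesulfonate) CC(C)(C)[Si](OS(=O)(=O)C(F)(F)F)(OS(=O)(=O)C(F)(F)F)C(C)(C)C
Why: Silylene formation across the 1,4-related O14 and O17 (first at the primary hydroxyl, then ring closure under dilution) gives the seven-membered ring that contains C14, C15 and C16.

Step 21
Reactants: 34 (7R)-2,2-di-tert-butyl-7-{(1R,2S,3E)-2-[(tert-butyldimethylsilyl)oxy]-1-chlorohex-3-en-1-yl}-1,3,2-dioxasilepan-5-one; 23 prop-2-en-1-yl (1S,3R,4S)-4-[(tert-butyldimethylsilyl)oxy]-3-{[(2E,4E,6E,8E,10Z,12R)-11-chloro-6,12-dimethyl-13-oxotrideca-2,4,6,8,10-pentaenoyl]oxy}cyclohexane-1-carboxylate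
Product: 37 prop-2-en-1-yl (1S,3R,4S)-4-[(tert-butyldimethylsilyl)oxy]-3-{[(2E,4E,6E,8E,10Z,12R,13R)-13-[(4R,7R)-2,2-di-tert-butyl-7-{(1R,2S,3E)-2-[(tert-butyldimethylsilyl)oxy]-1-chlorohex-3-en-1-yl}-5-oxo-1,3,2-dioxasilepan-4-yl]-11-chloro-13-hydroxy-6,12-dimethyltrideca-2,4,6,8,10-pentaenoyl]oxy}cyclohexane-1-carboxylate, via boron enolate 35 (not isolated), via boron aldolate 36 (not isolated)
Conditions: Cy2BCl, Et3N, Et2O, −78 → 0 °C; then 23, −78 → −20 °C; pH 7 buffer/MeOH (no peroxide)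
Reagents that add atoms: none
Why: Soft enolisation of 34 at the α-silyloxy methylene C14 gives enol borinate 35, whose C14=C15 bond lies inside the seven-membered ring so that O14 is forced trans to the boron-bearing oxygen (E enolate), and addition to aldehyde 23 through a chair Zimmerman–Traxler transition state gives aldolate 36 and then 37 on hydrolysis. The closest known reaction type is the anti-selective boron aldol of cyclic α-oxygenated ketones such as 2,2-dimethyl-1,3-dioxan-5-one; no ring is closed in this step. C14 is controlled by the ring-enforced enolate geometry (13,14-anti), and C13 by Felkin–Anh induction from C12 of the aldehyde (12,13-syn), which E enolates are expected to follow. The step needs enolisation at C14 and not at C16, which the acidifying α-oxygen and the more hindered, β-branched C16 should secure, and it needs C12 of the β,γ-unsaturated aldehyde to survive, which the non-basic −78 °C addition should secure. The allyl ester, the pentaenoate, both chlorides and the silyl ethers do not react with the borinate, and the peroxide-free work-up spares the polyene.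

Step 22
Reactants: 37 prop-2-en-1-yl (1S,3R,4S)-4-[(tert-butyldimethylsilyl)oxy]-3-{[(2E,4E,6E,8E,10Z,12R,13R)-13-[(4R,7R)-2,2-di-tert-butyl-7-{(1R,2S,3E)-2-[(tert-butyldimethylsilyl)oxy]-1-chlorohex-3-en-1-yl}-5-oxo-1,3,2-dioxasilepan-4-yl]-11-chloro-13-hydroxy-6,12-dimethyltrideca-2,4,6,8,10-pentaenoyl]oxy}cyclohexane-1-carboxylate
Product: 39 prop-2-en-1-yl (1S,3R,4S)-4-[(tert-butyldimethylsilyl)oxy]-3-{[(2E,4E,6E,8E,10Z,12R,13R)-13-[(4S,5S,7R)-2,2-di-tert-butyl-7-{(1R,2S,3E)-2-[(tert-butyldimethylsilyl)oxy]-1-chlorohex-3-en-1-yl}-5-hydroxy-1,3,2-dioxasilepan-4-yl]-11-chloro-13-hydroxy-6,12-dimethyltrideca-2,4,6,8,10-pentaenoyl]oxy}cyclohexane-1-carboxylate, via diethylboron chelate 38 (not isolated)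
Conditions: Et2BOMe, THF/MeOH, −78 °C; then NaBH4, −78 °C; AcOH, MeOH co-evaporation
Reagents that add atoms: none
Why: Narasaka–Prasad reduction, in which the boron chelate between the C13 hydroxyl and the C15 ketone is attacked by external hydride, should give the 13,15-syn alcohol (15S, anti to O14) while the esters, chlorides and silyl ethers are inert to NaBH4 at −78 °C.

Step 23
Reactants: 39 prop-2-en-1-yl (1S,3R,4S)-4-[(tert-butyldimethylsilyl)oxy]-3-{[(2E,4E,6E,8E,10Z,12R,13R)-13-[(4S,5S,7R)-2,2-di-tert-butyl-7-{(1R,2S,3E)-2-[(tert-butyldimethylsilyl)oxy]-1-chlorohex-3-en-1-yl}-5-hydroxy-1,3,2-dioxasilepan-4-yl]-11-chloro-13-hydroxy-6,12-dimethyltrideca-2,4,6,8,10-pentaenoyl]oxy}cyclohexane-1-carboxylate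
Product: 40 (1S,3R,4S)-4-[(tert-butyldimethylsilyl)oxy]-3-{[(2E,4E,6E,8E,10Z,12R,13R)-13-[(4S,5S,7R)-2,2-di-tert-butyl-7-{(1R,2S,3E)-2-[(tert-butyldimethylsilyl)oxy]-1-chlorohex-3-en-1-yl}-5-hydroxy-1,3,2-dioxasilepan-4-yl]-11-chloro-13-hydroxy-6,12-dimethyltrideca-2,4,6,8,10-pentaenoyl]oxy}cyclohexane-1-carboxylic acid
Conditions: Pd(PPh3)4 (5 mol %), morpholine, THF, 0 °C → rt, dark
Reagents that add atoms: none
Why: Tsuji–Trost deallylation frees the carboxylic acid under neutral conditions that leave the secondary pentaenoate ester, the alkenyl chloride and all silyl groups intact.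

Step 24
Reactants: 40 (1S,3R,4S)-4-[(tert-butyldimethylsilyl)oxy]-3-{[(2E,4E,6E,8E,10Z,12R,13R)-13-[(4S,5S,7R)-2,2-di-tert-butyl-7-{(1R,2S,3E)-2-[(tert-butyldimethylsilyl)oxy]-1-chlorohex-3-en-1-yl}-5-hydroxy-1,3,2-dioxasilepan-4-yl]-11-chloro-13-hydroxy-6,12-dimethyltrideca-2,4,6,8,10-pentaenoyl]oxy}cyclohexane-1-carboxylic acid
Product: 41 (1S,3R,4S)-3-{[(2E,4E,6E,8E,10Z,12R,13R,14S,15S,17R,18R,19S,20E)-11,18-dichloro-13,14,15,17,19-pentahydroxy-6,12-dimethyltricosa-2,4,6,8,10,20-hexaenoyl]oxy}-4-hydroxycyclohexane-1-carboxylic acid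
Conditions: HF·pyridine, pyridine, THF, 0 °C → rt, dark
Reagents that add atoms: none
Why: Fluoride cleaves both tert-butyldimethylsilyl ethers and the silylene in one operation, and the acidic, non-basic medium should keep the freed C17 and C19 hydroxyls from displacing the C18 chloride.

Compound list
1 | (1S)-cyclohex-3-ene-1-carboxylic acid | C1=CC[C@@H](C(=O)O)CC1 | starting material
2 | (1S,3R,4S)-3,4-dihydroxycyclohexane-1-carboxylic acid | O[C@@H]1C[C@@H](C(=O)O)CC[C@@H]1O | intermediate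
3 | prop-2-en-1-yl (1S,3R,4S)-3,4-dihydroxycyclohexane-1-carboxylate | O[C@@H]1C[C@@H](C(=O)OCC=C)CC[C@@H]1O | intermediate
4 | prop-2-en-1-yl (1S,3R,4S)-4-[(tert-butyldimethylsilyl)oxy]-3-hydroxycyclohexane-1-carboxylate | O[C@@H]1C[C@@H](C(=O)OCC=C)CC[C@@H]1O[Si](C)(C)C(C)(C)C | intermediate
5 | ethyl (2E)-4-(diethoxyphosphoryl)but-2-enoate | CCOC(=O)/C=C/CP(=O)(OCC)OCC | starting material
6 | (2E)-4-(diethoxyphosphoryl)but-2-enoic acid | OC(=O)/C=C/CP(=O)(OCC)OCC | intermediate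
7 | prop-2-en-1-yl (1S,3R,4S)-4-[(tert-butyldimethylsilyl)oxy]-3-{[(2E)-4-(diethoxyphosphoryl)but-2-enoyl]oxy}cyclohexane-1-carboxylate | CCOP(=O)(OCC)C/C=C/C(=O)O[C@@H]1C[C@@H](C(=O)OCC=C)CC[C@@H]1O[Si](C)(C)C(C)(C)C | intermediate
8 | (2E)-3-iodoprop-2-en-1-ol | OC/C=C/I | starting material
9 | 2-(triphenylphosphoranylidene)propanal | CC(C=O)=P(c1ccccc1)(c1ccccc1)c1ccccc1 | starting material
10 | (2E)-3-iodoprop-2-enal | O=C/C=C/I | intermediate
11 | (2E,4E)-5-iodo-2-methylpenta-2,4-dienal | O=C/C(C)=C/C=C/I | intermediate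
12 | methyl (2R)-3-hydroxy-2-methylpropanoate | COC(=O)[C@H](C)CO | starting material
13 | methyl (2R)-3-[(tert-butyldiphenylsilyl)oxy]-2-methylpropanoate | COC(=O)[C@H](C)CO[Si](c1ccccc1)(c1ccccc1)C(C)(C)C | intermediate
14 | dimethyl (1-diazo-2-oxopropyl)phosphonate | COP(=O)(OC)C(=[N+]=[N-])C(C)=O | starting material
15 | (2R)-3-[(tert-butyldiphenylsilyl)oxy]-2-methylpropanal | O=C[C@H](C)CO[Si](c1ccccc1)(c1ccccc1)C(C)(C)C | intermediate
16 | tert-butyl{[(2S)-2-methylbut-3-yn-1-yl]oxy}diphenylsilane | C#C[C@H](C)CO[Si](c1ccccc1)(c1ccccc1)C(C)(C)C | intermediate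
17 | dichloro[(1Z,3R)-4-[(tert-butyldiphenylsilyl)oxy]-2-chloro-3-methylbut-1-en-1-yl]borane | ClB(Cl)/C=C(Cl)/[C@H](C)CO[Si](c1ccccc1)(c1ccccc1)C(C)(C)C | intermediate
18 | tert-butyl{[(2R,3Z)-3-chloro-2-methyl-4-(4,4,5,5-tetramethyl-1,3,2-dioxaborolan-2-yl)but-3-en-1-yl]oxy}diphenylsilane | CC1(C)OB(/C=C(Cl)/[C@H](C)CO[Si](c2ccccc2)(c2ccccc2)C(C)(C)C)OC1(C)C | intermediate
19 | (2E,4E,6Z,8R)-9-[(tert-butyldiphenylsilyl)oxy]-7-chloro-2,8-dimethylnona-2,4,6-trienal | O=C/C(C)=C/C=C/C=C(Cl)/[C@H](C)CO[Si](c1ccccc1)(c1ccccc1)C(C)(C)C | intermediate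
20 | (2E,4E,6Z,8R)-7-chloro-9-hydroxy-2,8-dimethylnona-2,4,6-trienal | O=C/C(C)=C/C=C/C=C(Cl)/[C@H](C)CO | intermediate
21 | lithium salt of phosphonate 7 deprotonated at C4 | [Li+].CCOP(=O)(OCC)[CH-]/C=C/C(=O)O[C@@H]1C[C@@H](C(=O)OCC=C)CC[C@@H]1O[Si](C)(C)C(C)(C)C | intermediate
22 | prop-2-en-1-yl (1S,3R,4S)-4-[(tert-butyldimethylsilyl)oxy]-3-{[(2E,4E,6E,8E,10Z,12R)-11-chloro-13-hydroxy-6,12-dimethyltrideca-2,4,6,8,10-pentaenoyl]oxy}cyclohexane-1-carboxylate | OC[C@@H](C)/C(Cl)=C/C=C/C=C(C)/C=C/C=C/C(=O)O[C@@H]1C[C@@H](C(=O)OCC=C)CC[C@@H]1O[Si](C)(C)C(C)(C)C | intermediate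
23 | prop-2-en-1-yl (1S,3R,4S)-4-[(tert-butyldimethylsilyl)oxy]-3-{[(2E,4E,6E,8E,10Z,12R)-11-chloro-6,12-dimethyl-13-oxotrideca-2,4,6,8,10-pentaenoyl]oxy}cyclohexane-1-carboxylate | O=C[C@@H](C)/C(Cl)=C/C=C/C=C(C)/C=C/C=C/C(=O)O[C@@H]1C[C@@H](C(=O)OCC=C)CC[C@@H]1O[Si](C)(C)C(C)(C)C | intermediate
24 | (2E)-pent-2-enal | CC/C=C/C=O | starting material
25 | tributyl(prop-2-en-1-yl)stannane | C=CC[Sn](CCCC)(CCCC)CCCC | starting material
26 | (4R,5E)-octa-1,5-dien-4-ol | CC/C=C/[C@H](O)CC=C | intermediate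
27 | tert-butyl(dimethyl){[(4R,5E)-octa-1,5-dien-4-yl]oxy}silane | CC/C=C/[C@H](O[Si](C)(C)C(C)(C)C)CC=C | intermediate
28 | (3R,4E)-3-[(tert-butyldimethylsilyl)oxy]hept-4-enal | CC/C=C/[C@H](O[Si](C)(C)C(C)(C)C)CC=O | intermediate
29 | (2S,3S,4E)-3-[(tert-butyldimethylsilyl)oxy]-2-chlorohept-4-enal | CC/C=C/[C@H](O[Si](C)(C)C(C)(C)C)[C@H](Cl)C=O | intermediate
30 | 1-[(tert-butyldimethylsilyl)oxy]propan-2-one | CC(=O)CO[Si](C)(C)C(C)(C)C | starting material
31 | lithium 3-[(tert-butyldimethylsilyl)oxy]prop-1-en-2-olate | [Li+].C=C([O-])CO[Si](C)(C)C(C)(C)C | intermediate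
32 | (4R,5R,6S,7E)-1,6-bis[(tert-butyldimethylsilyl)oxy]-5-chloro-4-hydroxydec-7-en-2-one | CC/C=C/[C@H](O[Si](C)(C)C(C)(C)C)[C@H](Cl)[C@H](O)CC(=O)CO[Si](C)(C)C(C)(C)C | intermediate
33 | (4R,5R,6S,7E)-6-[(tert-butyldimethylsilyl)oxy]-5-chloro-1,4-dihydroxydec-7-en-2-one | CC/C=C/[C@H](O[Si](C)(C)C(C)(C)C)[C@H](Cl)[C@H](O)CC(=O)CO | intermediate
34 | (7R)-2,2-di-tert-butyl-7-{(1R,2S,3E)-2-[(tert-butyldimethylsilyl)oxy]-1-chlorohex-3-en-1-yl}-1,3,2-dioxasilepan-5-one | CC/C=C/[C@H](O[Si](C)(C)C(C)(C)C)[C@H](Cl)[C@H]1CC(=O)CO[Si](C(C)(C)C)(C(C)(C)C)O1 | intermediate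
35 | dicyclohexylboron enolate of 34 (ring C14=C15 alkene, O14 trans to O–B) | CC/C=C/[C@H](O[Si](C)(C)C(C)(C)C)[C@H](Cl)[C@H]1C/C(OB(C2CCCCC2)C2CCCCC2)=C\O[Si](C(C)(C)C)(C(C)(C)C)O1 | intermediate
36 | O13-dicyclohexylboryl aldolate of 37 | CC/C=C/[C@H](O[Si](C)(C)C(C)(C)C)[C@H](Cl)[C@H]1CC(=O)[C@H](O[Si](C(C)(C)C)(C(C)(C)C)O1)[C@H](OB(C2CCCCC2)C2CCCCC2)[C@@H](C)/C(Cl)=C/C=C/C=C(C)/C=C/C=C/C(=O)O[C@@H]2C[C@@H](C(=O)OCC=C)CC[C@@H]2O[Si](C)(C)C(C)(C)C | intermediate
37 | prop-2-en-1-yl (1S,3R,4S)-4-[(tert-butyldimethylsilyl)oxy]-3-{[(2E,4E,6E,8E,10Z,12R,13R)-13-[(4R,7R)-2,2-di-tert-butyl-7-{(1R,2S,3E)-2-[(tert-butyldimethylsilyl)oxy]-1-chlorohex-3-en-1-yl}-5-oxo-1,3,2-dioxasilepan-4-yl]-11-chloro-13-hydroxy-6,12-dimethyltrideca-2,4,6,8,10-pentaenoyl]oxy}cyclohexane-1-carboxylate | CC/C=C/[C@H](O[Si](C)(C)C(C)(C)C)[C@H](Cl)[C@H]1CC(=O)[C@H](O[Si](C(C)(C)C)(C(C)(C)C)O1)[C@H](O)[C@@H](C)/C(Cl)=C/C=C/C=C(C)/C=C/C=C/C(=O)O[C@@H]2C[C@@H](C(=O)OCC=C)CC[C@@H]2O[Si](C)(C)C(C)(C)C | intermediate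
38 | O13-diethylboryl chelate of 37 | CC/C=C/[C@H](O[Si](C)(C)C(C)(C)C)[C@H](Cl)[C@H]1CC(=O)[C@H](O[Si](C(C)(C)C)(C(C)(C)C)O1)[C@H](OB(CC)CC)[C@@H](C)/C(Cl)=C/C=C/C=C(C)/C=C/C=C/C(=O)O[C@@H]2C[C@@H](C(=O)OCC=C)CC[C@@H]2O[Si](C)(C)C(C)(C)C | intermediate
39 | prop-2-en-1-yl (1S,3R,4S)-4-[(tert-butyldimethylsilyl)oxy]-3-{[(2E,4E,6E,8E,10Z,12R,13R)-13-[(4S,5S,7R)-2,2-di-tert-butyl-7-{(1R,2S,3E)-2-[(tert-butyldimethylsilyl)oxy]-1-chlorohex-3-en-1-yl}-5-hydroxy-1,3,2-dioxasilepan-4-yl]-11-chloro-13-hydroxy-6,12-dimethyltrideca-2,4,6,8,10-pentaenoyl]oxy}cyclohexane-1-carboxylate | CC/C=C/[C@H](O[Si](C)(C)C(C)(C)C)[C@H](Cl)[C@H]1C[C@H](O)[C@H](O[Si](C(C)(C)C)(C(C)(C)C)O1)[C@H](O)[C@@H](C)/C(Cl)=C/C=C/C=C(C)/C=C/C=C/C(=O)O[C@@H]2C[C@@H](C(=O)OCC=C)CC[C@@H]2O[Si](C)(C)C(C)(C)C | intermediate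
40 | (1S,3R,4S)-4-[(tert-butyldimethylsilyl)oxy]-3-{[(2E,4E,6E,8E,10Z,12R,13R)-13-[(4S,5S,7R)-2,2-di-tert-butyl-7-{(1R,2S,3E)-2-[(tert-butyldimethylsilyl)oxy]-1-chlorohex-3-en-1-yl}-5-hydroxy-1,3,2-dioxasilepan-4-yl]-11-chloro-13-hydroxy-6,12-dimethyltrideca-2,4,6,8,10-pentaenoyl]oxy}cyclohexane-1-carboxylic acid | CC/C=C/[C@H](O[Si](C)(C)C(C)(C)C)[C@H](Cl)[C@H]1C[C@H](O)[C@H](O[Si](C(C)(C)C)(C(C)(C)C)O1)[C@H](O)[C@@H](C)/C(Cl)=C/C=C/C=C(C)/C=C/C=C/C(=O)O[C@@H]2C[C@@H](C(=O)O)CC[C@@H]2O[Si](C)(C)C(C)(C)C | intermediate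
41 | (1S,3R,4S)-3-{[(2E,4E,6E,8E,10Z,12R,13R,14S,15S,17R,18R,19S,20E)-11,18-dichloro-13,14,15,17,19-pentahydroxy-6,12-dimethyltricosa-2,4,6,8,10,20-hexaenoyl]oxy}-4-hydroxycyclohexane-1-carboxylic acid | CC/C=C/[C@H](O)[C@H](Cl)[C@H](O)C[C@H](O)[C@H](O)[C@H](O)[C@@H](C)/C(Cl)=C/C=C/C=C(C)/C=C/C=C/C(=O)O[C@@H]1C[C@@H](C(=O)O)CC[C@@H]1O | target

Total step count: 24.
Longest linear sequence: 11 steps (24 → 41 through steps 14–24; equally 12 → 41 through steps 7–13 and 21–24).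

Steps most likely to fail

1. Step 21 (key aldol). The amine and boron chloride may remove a C16 proton instead of a C14 proton, and the resulting enolate can expel O17 and open the silylene ring. The ring stereocentre C17 may oppose the Felkin preference of the aldehyde and erode facial selectivity. Aldehyde 23 may epimerise at C12, or move its C10=C11 bond into conjugation, if the addition is slow. The fallback forms the same C13–C14 bond by alkenylmetal addition instead of aldol; it sets out from 29 (with 23 as partner) and comes back to the route at 41. Propargyl bromide and Zn (THF, aq NH4Cl) would add to 29 under the same polar control to give the 17,18-anti homopropargylic alcohol F1, and TBSOTf/2,6-lutidine would give the bis-silyl alkyne F2. Hydrozirconation of F2 (Cp2Zr(H)Cl), transmetalation with Me2Zn and Felkin-selective addition of the E-alkenylzinc to 23 would give the allylic alcohol F3. Matched Sharpless epoxidation directed by the C13 hydroxyl (Ti(OiPr)4, D-(−)-diisopropyl tartrate, t-BuOOH, 4 Å MS) would give the erythro trans-14,15-epoxy alcohol F4 without touching the other alkenes. Ti(OiPr)4-mediated opening with chloroacetic acid at C15, with inversion, would give the C15 chloroacetate F5, and thiourea/NaHCO3 would free the triol F6. Pd(PPh3)4/morpholine would then give the acid F7, and HF·pyridine would give 41.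

2. Step 17 (α-chlorination). The enamine of the β-silyloxy aldehyde may lose silanol (β-elimination to the dienal) faster than it is chlorinated, and the product may epimerise at C18 during isolation. The fallback replaces chlorination of a preformed aldehyde by an aldol that brings the chlorine in; it sets out from 24 and comes back at 29. The E enol borinate of S-tert-butyl chlorothioacetate, made with a menthone-derived bis(menthylmethyl)boron bromide and Et3N, would add to 24 in a reagent-controlled anti aldol to give the anti-chlorohydrin thioester F8. TBSOTf/2,6-lutidine would give the silyl ether F9, and i-Bu2AlH at −78 °C would reduce the thioester to 29.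

3. Step 9 (chloroboration). BCl3 may cleave the silyl ether, HCl may add instead of B–Cl, or the alkenylboron may protodeboronate on esterification. The fallback builds the chloroalkene by conjugate hydrochlorination and the triene by olefination; it sets out from 16 and comes back at 19. n-BuLi then ethyl chloroformate would give the ynoate F10, and LiCl in AcOH at 70 °C would add HCl anti to give the (Z)-β-chloroenoate F11. i-Bu2AlH would give the allylic alcohol F12 and MnO2 the enal F13. Horner–Wadsworth–Emmons reaction with ethyl (2E)-4-(diethoxyphosphoryl)-2-methylbut-2-enoate (LiN(SiMe3)2) would give the trienoate F14, i-Bu2AlH the trienol F15, and MnO2 the trienal 19.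

Further compounds
F1 | step 21 | (4R,5R,6S,7E)-6-[(tert-butyldimethylsilyl)oxy]-5-chlorodec-7-en-1-yn-4-ol | CC/C=C/[C@H](O[Si](C)(C)C(C)(C)C)[C@H](Cl)[C@H](O)CC#C
F2 | step 21 | (4R,5R,6S,7E)-4,6-bis[(tert-butyldimethylsilyl)oxy]-5-chlorodec-7-en-1-yne | CC/C=C/[C@H](O[Si](C)(C)C(C)(C)C)[C@H](Cl)[C@H](O[Si](C)(C)C(C)(C)C)CC#C
F3 | step 21 | prop-2-en-1-yl (1S,3R,4S)-4-[(tert-butyldimethylsilyl)oxy]-3-{[(2E,4E,6E,8E,10Z,12R,13S,14E,17R,18R,19S,20E)-17,19-bis[(tert-butyldimethylsilyl)oxy]-11,18-dichloro-13-hydroxy-6,12-dimethyltricosa-2,4,6,8,10,14,20-heptaenoyl]oxy}cyclohexane-1-carboxylate | CC/C=C/[C@H](O[Si](C)(C)C(C)(C)C)[C@H](Cl)[C@H](O[Si](C)(C)C(C)(C)C)C/C=C/[C@H](O)[C@@H](C)/C(Cl)=C/C=C/C=C(C)/C=C/C=C/C(=O)O[C@@H]1C[C@@H](C(=O)OCC=C)CC[C@@H]1O[Si](C)(C)C(C)(C)C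
F4 | step 21 | trans-14,15-epoxide of F3 on the face anti to the C13 hydroxyl (erythro epoxy alcohol) | CC/C=C/[C@H](O[Si](C)(C)C(C)(C)C)[C@H](Cl)[C@H](O[Si](C)(C)C(C)(C)C)C[C@H]1O[C@@H]1[C@H](O)[C@@H](C)/C(Cl)=C/C=C/C=C(C)/C=C/C=C/C(=O)O[C@@H]2C[C@@H](C(=O)OCC=C)CC[C@@H]2O[Si](C)(C)C(C)(C)C
F5 | step 21 | allyl ester of the target carrying a 15-O-chloroacetate and tert-butyldimethylsilyl ethers at O17, O19 and O4' (13R,14R,15S) | CC/C=C/[C@H](O[Si](C)(C)C(C)(C)C)[C@H](Cl)[C@H](O[Si](C)(C)C(C)(C)C)C[C@H](OC(=O)CCl)[C@H](O)[C@H](O)[C@@H](C)/C(Cl)=C/C=C/C=C(C)/C=C/C=C/C(=O)O[C@@H]1C[C@@H](C(=O)OCC=C)CC[C@@H]1O[Si](C)(C)C(C)(C)C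
F6 | step 21 | allyl ester of the target carrying tert-butyldimethylsilyl ethers at O17, O19 and O4' | CC/C=C/[C@H](O[Si](C)(C)C(C)(C)C)[C@H](Cl)[C@H](O[Si](C)(C)C(C)(C)C)C[C@H](O)[C@H](O)[C@H](O)[C@@H](C)/C(Cl)=C/C=C/C=C(C)/C=C/C=C/C(=O)O[C@@H]1C[C@@H](C(=O)OCC=C)CC[C@@H]1O[Si](C)(C)C(C)(C)C
F7 | step 21 | target acid carrying tert-butyldimethylsilyl ethers at O17, O19 and O4' | CC/C=C/[C@H](O[Si](C)(C)C(C)(C)C)[C@H](Cl)[C@H](O[Si](C)(C)C(C)(C)C)C[C@H](O)[C@H](O)[C@H](O)[C@@H](C)/C(Cl)=C/C=C/C=C(C)/C=C/C=C/C(=O)O[C@@H]1C[C@@H](C(=O)O)CC[C@@H]1O[Si](C)(C)C(C)(C)C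
F8 | step 17 | S-tert-butyl (2S,3S,4E)-2-chloro-3-hydroxyhept-4-enethioate | CC/C=C/[C@H](O)[C@H](Cl)C(=O)SC(C)(C)C
F9 | step 17 | S-tert-butyl (2S,3S,4E)-3-[(tert-butyldimethylsilyl)oxy]-2-chlorohept-4-enethioate | CC/C=C/[C@H](O[Si](C)(C)C(C)(C)C)[C@H](Cl)C(=O)SC(C)(C)C
F10 | step 9 | ethyl (4S)-5-[(tert-butyldiphenylsilyl)oxy]-4-methylpent-2-ynoate | CCOC(=O)C#C[C@H](C)CO[Si](c1ccccc1)(c1ccccc1)C(C)(C)C
F11 | step 9 | ethyl (2Z,4R)-5-[(tert-butyldiphenylsilyl)oxy]-3-chloro-4-methylpent-2-enoate | CCOC(=O)/C=C(Cl)/[C@H](C)CO[Si](c1ccccc1)(c1ccccc1)C(C)(C)C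
F12 | step 9 | (2Z,4R)-5-[(tert-butyldiphenylsilyl)oxy]-3-chloro-4-methylpent-2-en-1-ol | OC/C=C(Cl)/[C@H](C)CO[Si](c1ccccc1)(c1ccccc1)C(C)(C)C
F13 | step 9 | (2Z,4R)-5-[(tert-butyldiphenylsilyl)oxy]-3-chloro-4-methylpent-2-enal | O=C/C=C(Cl)/[C@H](C)CO[Si](c1ccccc1)(c1ccccc1)C(C)(C)C
F14 | step 9 | ethyl (2E,4E,6Z,8R)-9-[(tert-butyldiphenylsilyl)oxy]-7-chloro-2,8-dimethylnona-2,4,6-trienoate | CCOC(=O)/C(C)=C/C=C/C=C(Cl)/[C@H](C)CO[Si](c1ccccc1)(c1ccccc1)C(C)(C)C
F15 | step 9 | (2E,4E,6Z,8R)-9-[(tert-butyldiphenylsilyl)oxy]-7-chloro-2,8-dimethylnona-2,4,6-trien-1-ol | OC/C(C)=C/C=C/C=C(Cl)/[C@H](C)CO[Si](c1ccccc1)(c1ccccc1)C(C)(C)C
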